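In azulene numbering the seven-membered ring carries the C6=C7 alkene and, at C4, an oxygen that can be written as a C3a=C4 enol ether: a cyclohepta-1,4-diene, the retron of a divinylcyclopropane rearrangement. The ring is therefore cut at C5–C6 and C8–C8a into a vinylcarbenoid (C6, C7, C8) and a 2-silyloxydiene (C5=C4–C3a=C8a) on the cyclopentene. One rhodium-catalysed cyclopropanation/Cope cascade forms both bonds and the quaternary C8a. Ten of the diene's eleven carbons and its C3 carbinol stereocentre come from (S)-terpinen-4-ol by ozonolytic ring cleavage and aldol re-closure; C3a and C4 are then relayed from C3.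

Key step: step 9

Assumption: (S)-(+)-terpinen-4-ol is used as commercial material of high enantiomeric purity; locants in the text follow the azulene numbering of the target (C3 carbinol, C3a and C8a ring fusion, C4 ester carbon).

Step 1
Reactants: 1 (S)-terpinen-4-ol
Product: 2 triethyl{[(1S)-4-methyl-1-(propan-2-yl)cyclohex-3-en-1-yl]oxy}silane
Conditions: TESOTf, 2,6-lutidine, CH2Cl2, 0 °C
Reagents that add atoms: triethylsilyl trifluoromethanesulfonate, CC[Si](CC)(CC)OS(=O)(=O)C(F)(F)F
Why: Silyl triflate silylation of the hindered tertiary alcohol; the ether blocks retro-aldol cleavage of the β-oxy carbonyl compounds that follow and leaves the stereocentre (future C3) untouched.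

Step 2
Reactants: 2 triethylsilyl ether of terpinen-4-ol
Product: 4 (3S)-6-oxo-3-(propan-2-yl)-3-[(triethylsilyl)oxy]heptanal, via ozonide 3 (not isolated)
Conditions: O3, CH2Cl2, −78 °C; then PPh3, −78 °C → rt
Reagents that add atoms: ozone, [O-][O+]=O
Why: Ozonolysis with reductive work-up cleaves the only C=C bond to an aldehyde and a methyl ketone; the quaternary carbinol centre is not involved.

Step 3
Reactants: 4 keto aldehyde
Product: 6 (5R)-2-methyl-5-(propan-2-yl)-5-[(triethylsilyl)oxy]cyclopent-1-ene-1-carbaldehyde, via aldol adduct 5 (not isolated)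
Conditions: piperidine (0.3 equiv), AcOH (0.3 equiv), PhMe, 60 °C
Reagents that add atoms: none
Why: Enamine-mediated intramolecular aldol condensation (5-enolexo-exo-trig, as in the closure of 6-oxoheptanals to 2-methylcyclopentenecarbaldehydes); acid-assisted loss of the new hydroxyl should be preferred over loss of the hindered, weakly basic silyloxy group, and no stereocentre is formed.

Step 4
Reactants: 6 enal
Product: 7 1-[(5R)-2-methyl-5-(propan-2-yl)-5-[(triethylsilyl)oxy]cyclopent-1-en-1-yl]ethan-1-ol (carbinol epimers)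
Conditions: MeMgBr, THF, −78 → 0 °C
Reagents that add atoms: methylmagnesium bromide, C[Mg]Br
Why: Grignard 1,2-addition to the hindered enal supplies the future C5; the new carbinol centre is uncontrolled and is removed in the next step.

Step 5
Reactants: 7 allylic alcohol
Product: 8 1-[(5R)-2-methyl-5-(propan-2-yl)-5-[(triethylsilyl)oxy]cyclopent-1-en-1-yl]ethan-1-one
Conditions: Dess–Martin periodinane, NaHCO3, CH2Cl2, 0 °C → rt
Reagents that add atoms: none
Why: Dess–Martin oxidation of the secondary allylic alcohol under buffered conditions that spare the tertiary allylic silyl ether.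

Step 6
Reactants: 8 enone
Product: 9 tert-butyldimethyl({1-[(5R)-2-methyl-5-(propan-2-yl)-5-[(triethylsilyl)oxy]cyclopent-1-en-1-yl]ethenyl}oxy)silane
Conditions: TBSOTf, Et3N, CH2Cl2, −78 → 0 °C
Reagents that add atoms: tert-butyldimethylsilyl trifluoromethanesulfonate, CC(C)(C)[Si](C)(C)OS(=O)(=O)C(F)(F)F
Why: Soft enolisation and O-silylation at the acetyl methyl group gives the cross-conjugated 2-silyloxydiene, the usual outcome for 1-acetylcycloalkenes.

Step 7
Reactants: 10 ethyl diazoacetate; 11 acetaldehyde
Product: 12 ethyl 2-diazo-3-hydroxybutanoate (racemic)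
Conditions: DBU (10 mol %), MeCN, 0 °C → rt
Reagents that add atoms: none
Why: Base-catalysed aldol-type addition of the diazoacetate carbon to the aldehyde; the carbinol centre is lost in the next step.

Step 8
Reactants: 12 ethyl 2-diazo-3-hydroxybutanoate
Product: 14 ethyl 2-diazobut-3-enoate, via dichlorophosphate 13 (not isolated)
Conditions: POCl3, Et3N, CH2Cl2, 0 °C; used at once as a cold hexane solution
Reagents that add atoms: none
Why: Dehydration by phosphorylation and base-induced elimination, the standard route to vinyldiazoacetates; the product is used immediately because it cyclises to a pyrazole on standing.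

Step 9
Reactants: 9 silyloxydiene; 14 ethyl 2-diazobut-3-enoate
Product: 16 ethyl (3R,8aR)-4-[(tert-butyldimethylsilyl)oxy]-8a-methyl-3-(propan-2-yl)-3-[(triethylsilyl)oxy]-1,2,3,5,8,8a-hexahydroazulene-6-carboxylate, via divinylcyclopropane 15 (not isolated)
Conditions: Rh2(S-DOSP)4 (1 mol %), hexanes, −40 °C (slow addition of 14) → rt; then 60 °C
Reagents that add atoms: none
Why: Loss of N2 from 14 gives a rhodium vinylcarbenoid that cyclopropanates the terminal, most electron-rich C4=C5 enol ether of 9 to the cis-divinylcyclopropane 15 (new C5–C6 bond), and 15 then undergoes a boat [3,3] Cope rearrangement that breaks the C4–C6 cyclopropane bond and joins C8 to C8a. This is the tandem cyclopropanation/Cope formal [4+3] cycloaddition of vinyldiazoacetates with 2-siloxydienes, which is also known to build angular-methyl quaternary centres. The three-membered ring closes by [2+1] carbene transfer and the seven-membered ring by the concerted sigmatropic shift, driven by release of cyclopropane strain although the C8a methyl is endo in the boat. C8a is the only new stereocentre that survives; its configuration follows stereospecifically from that of the cyclopropane, which the chiral prolinate catalyst sets at the remote C4=C5 bond (the R catalyst gives the (1S,2R) cyclopropane from styrene and methyl phenyldiazoacetate, a sense that would lead to 8aS here, so the S catalyst is used), the C3 substituents lying too far from the forming bond to override it. The step needs chemoselectivity for the enol ether over the tetrasubstituted ring alkene, allylic C–H insertion and vinylogous attack, secured by the bulky donor/acceptor carbenoid in a hydrocarbon solvent, and cis placement of the two alkenyl groups, which is the normal preference of these carbenoids.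

Step 10
Reactants: 16 cycloadduct ester
Product: 17 [(3R,8aR)-4-[(tert-butyldimethylsilyl)oxy]-8a-methyl-3-(propan-2-yl)-3-[(triethylsilyl)oxy]-1,2,3,5,8,8a-hexahydroazulen-6-yl]methanol
Conditions: iBu2AlH, CH2Cl2, −78 °C; Rochelle salt work-up
Reagents that add atoms: none
Why: Hydride 1,2-reduction of the conjugated ester to the allylic alcohol; both silyl ethers and the enol ether are inert to the aluminium hydride.

Step 11
Reactants: 17 allylic alcohol
Product: 19 tert-butyl{[(3R,8aR)-6,8a-dimethyl-3-(propan-2-yl)-3-[(triethylsilyl)oxy]-1,2,3,5,8,8a-hexahydroazulen-4-yl]oxy}dimethylsilane, via allylic mesylate 18 (not isolated)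
Conditions: MsCl, Et3N, THF, −20 °C; then LiEt3BH (excess), −20 → 0 °C
Reagents that add atoms: none
Why: Allylic deoxygenation by sulfonate formation and direct SN2 hydride displacement at the primary carbon, which turns the ester carbon into the C6 methyl group without moving the C6=C7 double bond.

Step 12
Reactants: 19 silyl enol ether
Product: 21 (3R,3aR,8aR)-6,8a-dimethyl-3-(propan-2-yl)-3-[(triethylsilyl)oxy]-2,3,3a,5,8,8a-hexahydroazulen-4(1H)-one, via C3a-epimeric ketone 20 (not isolated)
Conditions: K2CO3, MeOH/THF, 0 °C → rt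
Reagents that add atoms: none
Why: Methanolysis of the silyl enol ether frees the C4 ketone, and reversible enolisation under the same conditions should equilibrate C3a to the trans-fused epimer, in which the C4 carbonyl carbon is trans to the isopropyl group on the cyclopentane (thermodynamic control relayed from C3); the silyl ether on C3 excludes retro-aldol opening.

Step 13
Reactants: 21 silyloxy ketone
Product: 22 (3R,3aR,8aR)-3-hydroxy-6,8a-dimethyl-3-(propan-2-yl)-2,3,3a,5,8,8a-hexahydroazulen-4(1H)-one
Conditions: HF·pyridine, pyridine, THF, 0 °C → rt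
Reagents that add atoms: none
Why: Buffered fluoride cleavage of the tertiary triethylsilyl ether under mildly acidic conditions that neither epimerise C3a nor dehydrate the β-hydroxy ketone.

Step 14
Reactants: 22 β-hydroxy ketone
Product: 23 (3R,3aS,4S,8aR)-6,8a-dimethyl-3-(propan-2-yl)-1,2,3,3a,4,5,8,8a-octahydroazulene-3,4-diol
Conditions: Me4NBH(OAc)3, MeCN/AcOH, −30 → 0 °C
Reagents that add atoms: none
Why: Evans–Saksena hydroxyl-directed reduction: the C3 hydroxyl exchanges onto boron and delivers hydride intramolecularly to the face of the C4 carbonyl that is syn to it, which should give the 3,4-anti diol with 4S configuration.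

Step 15
Reactants: 23 diol; 24 2,2-dimethyl-4H-1,3-benzodioxin-4-one
Product: 25 (3R,3aS,4S,8aR)-3-hydroxy-6,8a-dimethyl-3-(propan-2-yl)-1,2,3,3a,4,5,8,8a-octahydroazulen-4-yl 2-hydroxybenzoate
Conditions: NaN(SiMe3)2 (1.1 equiv), THF, 0 °C; then 24, 0 °C → rt; NH4Cl quench
Reagents that add atoms: none
Why: Acylation of the secondary alkoxide by ring-opening of the salicylic acid acetonide (transesterification with loss of acetone) releases the free phenol in the same step; the tertiary alkoxide is too hindered to compete and no stereocentre is touched.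

Compound list
1 | (S)-terpinen-4-ol, (1S)-4-methyl-1-(propan-2-yl)cyclohex-3-en-1-ol | CC1=CC[C@](O)(C(C)C)CC1 | starting material
2 | triethyl{[(1S)-4-methyl-1-(propan-2-yl)cyclohex-3-en-1-yl]oxy}silane | CC1=CC[C@](O[Si](CC)(CC)CC)(C(C)C)CC1 | intermediate
3 | secondary ozonide of 2, 1-methyl-4-(propan-2-yl)-4-[(triethylsilyl)oxy]-7,8,9-trioxabicyclo[4.2.1]nonane (carbinol centre unchanged) | CC12CC[C@@](O[Si](CC)(CC)CC)(C(C)C)CC(OO1)O2 | intermediate (not isolated)
4 | (3S)-6-oxo-3-(propan-2-yl)-3-[(triethylsilyl)oxy]heptanal | O=CC[C@](O[Si](CC)(CC)CC)(C(C)C)CCC(C)=O | intermediate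
5 | (5R)-2-hydroxy-2-methyl-5-(propan-2-yl)-5-[(triethylsilyl)oxy]cyclopentane-1-carbaldehyde (mixture at C1 and C2) | O=CC1C(C)(O)CC[C@@]1(O[Si](CC)(CC)CC)C(C)C | intermediate (not isolated)
6 | (5R)-2-methyl-5-(propan-2-yl)-5-[(triethylsilyl)oxy]cyclopent-1-ene-1-carbaldehyde | O=CC1=C(C)CC[C@@]1(O[Si](CC)(CC)CC)C(C)C | intermediate
7 | 1-[(5R)-2-methyl-5-(propan-2-yl)-5-[(triethylsilyl)oxy]cyclopent-1-en-1-yl]ethan-1-ol (carbinol epimers) | CC(O)C1=C(C)CC[C@@]1(O[Si](CC)(CC)CC)C(C)C | intermediate
8 | 1-[(5R)-2-methyl-5-(propan-2-yl)-5-[(triethylsilyl)oxy]cyclopent-1-en-1-yl]ethan-1-one | CC(=O)C1=C(C)CC[C@@]1(O[Si](CC)(CC)CC)C(C)C | intermediate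
9 | tert-butyldimethyl({1-[(5R)-2-methyl-5-(propan-2-yl)-5-[(triethylsilyl)oxy]cyclopent-1-en-1-yl]ethenyl}oxy)silane | C=C(O[Si](C)(C)C(C)(C)C)C1=C(C)CC[C@@]1(O[Si](CC)(CC)CC)C(C)C | intermediate
10 | ethyl diazoacetate | CCOC(=O)C=[N+]=[N-] | starting material
11 | acetaldehyde | CC=O | starting material
12 | ethyl 2-diazo-3-hydroxybutanoate (racemic) | CCOC(=O)C(=[N+]=[N-])C(C)O | intermediate
13 | ethyl 2-diazo-3-[(dichlorophosphoryl)oxy]butanoate | CCOC(=O)C(=[N+]=[N-])C(C)OP(Cl)(Cl)=O | intermediate (not isolated)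
14 | ethyl 2-diazobut-3-enoate | CCOC(=O)C(=[N+]=[N-])C=C | intermediate
15 | ethyl (1S,2R)-2-[(tert-butyldimethylsilyl)oxy]-1-ethenyl-2-[(5R)-2-methyl-5-(propan-2-yl)-5-[(triethylsilyl)oxy]cyclopent-1-en-1-yl]cyclopropane-1-carboxylate | CCOC(=O)[C@]1(C=C)C[C@@]1(O[Si](C)(C)C(C)(C)C)C2=C(C)CC[C@@]2(O[Si](CC)(CC)CC)C(C)C | intermediate (not isolated)
16 | ethyl (3R,8aR)-4-[(tert-butyldimethylsilyl)oxy]-8a-methyl-3-(propan-2-yl)-3-[(triethylsilyl)oxy]-1,2,3,5,8,8a-hexahydroazulene-6-carboxylate | CCOC(=O)C1=CC[C@@]2(C)CC[C@@](O[Si](CC)(CC)CC)(C(C)C)C2=C(O[Si](C)(C)C(C)(C)C)C1 | intermediate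
17 | [(3R,8aR)-4-[(tert-butyldimethylsilyl)oxy]-8a-methyl-3-(propan-2-yl)-3-[(triethylsilyl)oxy]-1,2,3,5,8,8a-hexahydroazulen-6-yl]methanol | OCC1=CC[C@@]2(C)CC[C@@](O[Si](CC)(CC)CC)(C(C)C)C2=C(O[Si](C)(C)C(C)(C)C)C1 | intermediate
18 | methanesulfonate of 17 | CS(=O)(=O)OCC1=CC[C@@]2(C)CC[C@@](O[Si](CC)(CC)CC)(C(C)C)C2=C(O[Si](C)(C)C(C)(C)C)C1 | intermediate (not isolated)
19 | tert-butyl{[(3R,8aR)-6,8a-dimethyl-3-(propan-2-yl)-3-[(triethylsilyl)oxy]-1,2,3,5,8,8a-hexahydroazulen-4-yl]oxy}dimethylsilane | CC1=CC[C@@]2(C)CC[C@@](O[Si](CC)(CC)CC)(C(C)C)C2=C(O[Si](C)(C)C(C)(C)C)C1 | intermediate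
20 | (3R,8aR)-6,8a-dimethyl-3-(propan-2-yl)-3-[(triethylsilyl)oxy]-2,3,3a,5,8,8a-hexahydroazulen-4(1H)-one, C3a epimer mixture | CC1=CC[C@@]2(C)CC[C@@](O[Si](CC)(CC)CC)(C(C)C)C2C(=O)C1 | intermediate (not isolated)
21 | (3R,3aR,8aR)-6,8a-dimethyl-3-(propan-2-yl)-3-[(triethylsilyl)oxy]-2,3,3a,5,8,8a-hexahydroazulen-4(1H)-one (trans-fused) | CC1=CC[C@@]2(C)CC[C@@](O[Si](CC)(CC)CC)(C(C)C)[C@@H]2C(=O)C1 | intermediate
22 | (3R,3aR,8aR)-3-hydroxy-6,8a-dimethyl-3-(propan-2-yl)-2,3,3a,5,8,8a-hexahydroazulen-4(1H)-one | CC1=CC[C@@]2(C)CC[C@@](O)(C(C)C)[C@@H]2C(=O)C1 | intermediate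
23 | (3R,3aS,4S,8aR)-6,8a-dimethyl-3-(propan-2-yl)-1,2,3,3a,4,5,8,8a-octahydroazulene-3,4-diol | CC1=CC[C@@]2(C)CC[C@@](O)(C(C)C)[C@@H]2[C@@H](O)C1 | intermediate
24 | 2,2-dimethyl-4H-1,3-benzodioxin-4-one | CC1(C)OC(=O)c2ccccc2O1 | starting material
25 | (3R,3aS,4S,8aR)-3-hydroxy-6,8a-dimethyl-3-(propan-2-yl)-1,2,3,3a,4,5,8,8a-octahydroazulen-4-yl 2-hydroxybenzoate | CC1=CC[C@@]2(C)CC[C@@](O)(C(C)C)[C@@H]2[C@@H](OC(=O)c2ccccc2O)C1 | target

Total step count: 15. Longest linear sequence: 13 steps (steps 1–6 and 9–15, from 1 to 25).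

Steps most likely to fail

Step 9. The boat Cope rearrangement may be slowed by the endo methyl group, so that the donor–acceptor cyclopropane opens heterolytically; the catalyst-set configuration is then lost and C8a epimers or open-chain products form.

Step 3. The aldehyde enamine may expel the β-silyloxy group, or the aldol adduct may dehydrate toward the silyloxy-bearing carbon, so that the carbinol centre is lost. The fallback sets out from 4 and closes the same C–C bond at the acid oxidation level. Pinnick oxidation (NaClO2, NaH2PO4, 2-methylbut-2-ene) should give (3S)-6-oxo-3-(propan-2-yl)-3-[(triethylsilyl)oxy]heptanoic acid F1. Nucleophile-catalysed aldol lactonisation (2-bromo-1-propylpyridinium triflate, 4-pyrrolidinopyridine, iPr2NEt, CH2Cl2) should give the bicyclic β-lactone (2R)-5-methyl-2-(propan-2-yl)-2-[(triethylsilyl)oxy]-6-oxabicyclo[3.2.0]heptan-7-one F2. Enolisation with LiN(SiMe3)2 should open the strained ring by E1cB loss of the carboxylate, which can only place the alkene toward the methyl-bearing carbon, giving (5R)-2-methyl-5-(propan-2-yl)-5-[(triethylsilyl)oxy]cyclopent-1-ene-1-carboxylic acid F3. MeLi (2 equiv) should convert the acid into the methyl ketone and return to the route at 8.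

Step 12. The enolate may lose the β-silyloxy group (E1cB), or the equilibrium may not favour the trans-fused epimer while the C3 oxygen is silylated. The fallback sets out from 19 and equilibrates the free alcohol instead. HF·pyridine should remove both silyl groups and give the hydroxy ketone as a mixture of 22 and its cis-fused epimer (3R,3aS,8aR)-3-hydroxy-6,8a-dimethyl-3-(propan-2-yl)-2,3,3a,5,8,8a-hexahydroazulen-4(1H)-one F4. Brief treatment with DBU in toluene should then equilibrate C3a, driven by the O–H···O=C hydrogen bond that only the trans-fused epimer can form, with an amine base that does not build up the alkoxide needed for retro-aldol cleavage. The fallback returns to the route at 22.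

Further compounds
F1 | step 3 | (3S)-6-oxo-3-(propan-2-yl)-3-[(triethylsilyl)oxy]heptanoic acid | OC(=O)C[C@](O[Si](CC)(CC)CC)(C(C)C)CCC(C)=O
F2 | step 3 | (2R)-5-methyl-2-(propan-2-yl)-2-[(triethylsilyl)oxy]-6-oxabicyclo[3.2.0]heptan-7-one | CC12CC[C@@](O[Si](CC)(CC)CC)(C(C)C)C1C(=O)O2
F3 | step 3 | (5R)-2-methyl-5-(propan-2-yl)-5-[(triethylsilyl)oxy]cyclopent-1-ene-1-carboxylic acid | OC(=O)C1=C(C)CC[C@@]1(O[Si](CC)(CC)CC)C(C)C
F4 | step 12 | (3R,3aS,8aR)-3-hydroxy-6,8a-dimethyl-3-(propan-2-yl)-2,3,3a,5,8,8a-hexahydroazulen-4(1H)-one | CC1=CC[C@@]2(C)CC[C@@](O)(C(C)C)[C@H]2C(=O)C1
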